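The rate constants were drawn at random within sensible limits; no experiment stands behind them.

Take one substrate unit and follow it through the flask, asking its chances at each fork.

substrate 18 mM (fed, over 10 min); other conformer 1.80 mM; catalyst 0.90 mM; time 1.5 h

- why nothing more happens at 1.5 h, or that something still does (other conformer counts as not reacted) (it is still moving / no working catalyst is left / forward and back rates have come level / all of the substrate has reacted)
- how much of the substrate and other conformer together has reacted by 1.5 h
- how much target there is at 1.5 h, in percent of the substrate and other conformer together charged

- percent here means substrate units held: one side product counts as two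
- in a conversion other conformer counts as not yet reacted
- the reaction counts as stopped when no species that holds the substrate and other conformer together changes by six tenths of a point or more over the second half of the time
- run time (flask): 1.5 h

    substrate ⇌ other conformer (K1 = 0.063, k1 = 0.0013 s⁻¹)
    substrate + catalyst → catalyst + target (k2 = 3.8 M⁻¹ s⁻¹)
    catalyst + other conformer → catalyst + isomer of the product (k3 = 7.0 M⁻¹ s⁻¹)
    substrate + target → side product (k4 = 0.11 M⁻¹ s⁻¹)
    substrate → uncatalysed product (k5 = 0.0039 s⁻¹)

Both catalysed steps return the catalyst, so treat [catalyst] as constant, which makes them first-order drains (pseudo-first-order). Define the fork ratio r, the catalysed rate constant times [catalyst] over the uncatalysed rate constant: 0.00342 s⁻¹ over 0.0039 s⁻¹ gives 0.877 target made per uncatalysed product.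

Next, reckon the detour. Substrate becomes other conformer at 0.0013 s⁻¹. Other conformer returns at 0.0206 s⁻¹, faster than it goes to isomer of the product at 0.00630 s⁻¹, so its chance of return is 76.6%. That leaves a leak of 3.04 × 10⁻⁴ s⁻¹.

| Exit | Drain | Chance |
|---|---|---|
| target | 0.00342 s⁻¹ | 44.9% |
| uncatalysed product | 0.0039 s⁻¹ | 51.2% |
| isomer of the product | 3.04 × 10⁻⁴ s⁻¹ | 3.99% |

The time constant is 2.19 min, short against the run, so expect a conversion of >99.9%. The charged other conformer returns by the same chance, which puts 97.9% of the charge through the fork. Commit to 44.0% target made.

The weak link is that substrate also eats target. Reforge it with the exposure, the rate constant of that step times the time integral of [substrate], which is 0.280. With target formed evenly along that exposure, its mean survival is 87.2%, and my figure becomes 38.3%.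

The forecast says all of the substrate has reacted, with conversion 100% and target 36.6%, a little below my figure: “By 1.5 h everything has reacted”.

The simulation reports: all of the substrate has reacted, with conversion 100% and target 36.6%.

Remove the uncatalysed path from the flask and target rises from 36.6% to 60.0%, a gain of 23 percentage points, which is 37% of what is missing. Target made, counted as target plus half of the side product, stands to uncatalysed product in the flask as 0.877, against r of 0.877. In the neighbour with 1.5 mM of catalyst, r becomes 1.46, so expect target made to exceed uncatalysed product. That neighbour holds 47.4% target against 35.8% uncatalysed product, a ratio, counted the same way, of 1.46.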